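**Retrosynthetic overview**

1. The target comes from heptabenzyl 8-bromo dimer 19 by global hydrogenolysis; the C3 carbinol of 19 comes from the 2,4-cis flavan-3-one 18 by hydride delivery to the face opposite both aryl groups.
2. Key disconnection: 18 comes from dihydrobenzofuran α-silyloxy aldehyde 12 and 8-bromo-tetra-O-benzylcatechin 15. A Friedel–Crafts bond forms between the aldehyde carbon (future C4) and C6 of the catechin unit, then a semipinacol 1,2-shift of the ring-fusion aryl carbon turns the five-membered ring O1–C2–C3–C4a–C8a into the six-membered pyran ring C (O1–C2–C3–C4–C4a–C8a).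
3. Enabling feature: C4a of ring A is para to the C7 oxygen and ortho to O1, which makes it an excellent migrating group; the cation it migrates to is stabilised by the 5,7,8a-trioxygenated ring A of the catechin unit.
4. 12 comes from the Katsuki–Sharpless epoxide of an (E)-2,3-diarylallyl alcohol, made from an isoaurone (2,4-dihydroxyphenylacetic acid lactone plus 3,4-bis(benzyloxy)benzaldehyde); phenoxide 5-exo opening of the epoxide sets C2 (R).
5. Ring order: temporary lactone ring, then dihydrofuran ring, then pyran ring C by expansion; rings A and B and the whole lower catechin unit (rings D, E, F) enter preformed.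

Key step: step 12

Remark: the target is read as an all-cis (2R,3R,4S) 7,3',4'-trihydroxyflavan-3-ol unit (2-aryl, 3-OH and 4-aryl on one face of ring C) bonded from C4 to C6 of (2R,3S)-catechin; compounds 1, 3 and 13 are taken as commercial.

**Route**

Step 1
Reactants: 1 2,4-dihydroxyphenylacetic acid
Product: 2 6-hydroxy-1-benzofuran-2(3H)-one
Conditions: p-TsOH·H2O (5 mol %), toluene, reflux, Dean–Stark
Reagents that add atoms: none
Why: Acid-catalysed lactonisation of the ortho-hydroxyphenylacetic acid should close the five-membered aryl lactone, driven by azeotropic removal of water, while the para hydroxyl cannot reach the acid.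

Step 2
Reactants: 2 6-hydroxy-1-benzofuran-2(3H)-one; 3 3,4-bis(benzyloxy)benzaldehyde
Product: 4 (E)-3-[3,4-bis(benzyloxy)benzylidene]-6-hydroxy-1-benzofuran-2(3H)-one
Conditions: piperidine (10 mol %), AcOH (10 mol %), toluene, reflux, Dean–Stark; recrystallisation, exclusion of light
Reagents that add atoms: none
Why: Knoevenagel condensation at the acidic C3 methylene of the 2-coumaranone should give the isoaurone, with the E isomer (new aryl syn to the benzo ring, anti to the lactone carbonyl) expected to predominate as in related 3-arylidene lactones and to be purified by crystallisation.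

Step 3
Reactants: 4 (E)-3-[3,4-bis(benzyloxy)benzylidene]-6-hydroxy-1-benzofuran-2(3H)-one
Product: 5 (E)-6-(benzyloxy)-3-[3,4-bis(benzyloxy)benzylidene]-1-benzofuran-2(3H)-one
Conditions: BnBr (1.2 equiv), K2CO3, acetone, 50 °C, dark
Reagents that add atoms: benzyl bromide, BrCc1ccccc1
Why: Williamson etherification of the only phenol; the alkylidene lactone has no acidic C–H left, so C-alkylation is excluded.

Step 4
Reactants: 5 (E)-6-(benzyloxy)-3-[3,4-bis(benzyloxy)benzylidene]-1-benzofuran-2(3H)-one
Product: 6 (E)-2-[4-(benzyloxy)-2-hydroxyphenyl]-3-[3,4-bis(benzyloxy)phenyl]prop-2-en-1-ol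
Conditions: i-Bu2AlH (3.5 equiv), CH2Cl2, −78 to 0 °C; aq. KNaC4H4O6 work-up
Reagents that add atoms: none
Why: 1,2-selective aluminium hydride reduction of the α,β-unsaturated aryl lactone should open it to the allylic alcohol and the free phenol with retention of the alkene geometry.

Step 5
Reactants: 6 (E)-2-[4-(benzyloxy)-2-hydroxyphenyl]-3-[3,4-bis(benzyloxy)phenyl]prop-2-en-1-ol
Product: 7 (E)-2-[2-(allyloxy)-4-(benzyloxy)phenyl]-3-[3,4-bis(benzyloxy)phenyl]prop-2-en-1-ol
Conditions: allyl bromide (1.1 equiv), K2CO3, acetone, 40 °C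
Reagents that add atoms: allyl bromide, C=CCBr
Why: Chemoselective Williamson O-allylation of the phenol (far more acidic than the primary alcohol) masks it for the titanium-mediated epoxidation.

Step 6
Reactants: 7 (E)-2-[2-(allyloxy)-4-(benzyloxy)phenyl]-3-[3,4-bis(benzyloxy)phenyl]prop-2-en-1-ol
Product: 8 [(2S,3S)-2-[2-(allyloxy)-4-(benzyloxy)phenyl]-3-[3,4-bis(benzyloxy)phenyl]oxiran-2-yl]methanol
Conditions: Ti(Oi-Pr)4 (0.2 equiv), L-(+)-diisopropyl tartrate (0.25 equiv), t-BuOOH (2 equiv, isooctane), 4 Å MS, CH2Cl2, −25 °C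
Reagents that add atoms: tert-butyl hydroperoxide, CC(C)(C)OO
Why: Katsuki–Sharpless asymmetric epoxidation of an (E)-2,3-diarylallyl alcohol, a favourable substrate class, in which the L-(+)-tartrate ligand should direct oxygen to the face giving the 2S,3S epoxide (same sense as for (E)-cinnamyl alcohol); the terminal allyl ether alkene is not an allylic alcohol and stays untouched.

Step 7
Reactants: 8 [(2S,3S)-2-[2-(allyloxy)-4-(benzyloxy)phenyl]-3-[3,4-bis(benzyloxy)phenyl]oxiran-2-yl]methanol
Product: 10 (2R,3S)-6-(benzyloxy)-2-[3,4-bis(benzyloxy)phenyl]-3-(hydroxymethyl)-2,3-dihydro-1-benzofuran-3-ol, via epoxy phenol 9 (not isolated)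
Conditions: Pd(PPh3)4 (5 mol %), K2CO3 (2 equiv), MeOH/THF, rt
Reagents that add atoms: none
Why: Allyl transfer to methanol catalysed by zerovalent palladium (Tsuji–Trost deallylation) frees the phenoxide, which should open the epoxide by 5-exo-tet SN2 attack at the benzylic carbon (4-exo attack at the quaternary carbon is disfavoured), so that inversion sets C2 as R while the tertiary carbinol keeps its configuration with the hydroxyl cis to the 2-aryl group.

Step 8
Reactants: 10 (2R,3S)-6-(benzyloxy)-2-[3,4-bis(benzyloxy)phenyl]-3-(hydroxymethyl)-2,3-dihydro-1-benzofuran-3-ol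
Product: 11 (2R,3R)-6-(benzyloxy)-2-[3,4-bis(benzyloxy)phenyl]-3-hydroxy-2,3-dihydro-1-benzofuran-3-carbaldehyde
Conditions: IBX (1.5 equiv), DMSO, rt
Reagents that add atoms: none
Why: 2-Iodoxybenzoic acid oxidises the primary alcohol of a 1,2-diol to the aldehyde without glycol cleavage; the tertiary hydroxyl is inert and the quaternary α-carbon cannot epimerise.

Step 9
Reactants: 11 (2R,3R)-6-(benzyloxy)-2-[3,4-bis(benzyloxy)phenyl]-3-hydroxy-2,3-dihydro-1-benzofuran-3-carbaldehyde
Product: 12 (2R,3R)-6-(benzyloxy)-2-[3,4-bis(benzyloxy)phenyl]-3-[(trimethylsilyl)oxy]-2,3-dihydro-1-benzofuran-3-carbaldehyde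
Conditions: TMSOTf (1.3 equiv), 2,6-lutidine (2 equiv), CH2Cl2, −78 °C
Reagents that add atoms: trimethylsilyl trifluoromethanesulfonate, C[Si](C)(C)OS(=O)(=O)C(F)(F)F
Why: Silylation of the hindered tertiary hydroxyl with a silyl triflate under buffered conditions caps the oxygen that must later act only as the electron-releasing group of the semipinacol shift and not as a leaving group.

Step 10
Reactants: 13 (+)-catechin
Product: 14 (2R,3S)-5,7-bis(benzyloxy)-2-[3,4-bis(benzyloxy)phenyl]chroman-3-ol
Conditions: BnBr (4.4 equiv), K2CO3, DMF, 0 °C to rt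
Reagents that add atoms: benzyl bromide, BrCc1ccccc1
Why: Williamson benzylation of the four phenols; the secondary C3 hydroxyl is not alkylated under carbonate conditions and both stereocentres are untouched.

Step 11
Reactants: 14 (2R,3S)-5,7-bis(benzyloxy)-2-[3,4-bis(benzyloxy)phenyl]chroman-3-ol
Product: 15 (2R,3S)-5,7-bis(benzyloxy)-2-[3,4-bis(benzyloxy)phenyl]-8-bromochroman-3-ol
Conditions: NBS (1.0 equiv), CH2Cl2, −78 °C to rt
Reagents that add atoms: N-bromosuccinimide, O=C1CCC(=O)N1Br
Why: Electrophilic aromatic bromination of ring A should take place regioselectively at C8, the more reactive of the two free positions, which blocks it and leaves C6 as the only nucleophilic site.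

Step 12
Reactants: 12 (2R,3R)-6-(benzyloxy)-2-[3,4-bis(benzyloxy)phenyl]-3-[(trimethylsilyl)oxy]-2,3-dihydro-1-benzofuran-3-carbaldehyde; 15 (2R,3S)-5,7-bis(benzyloxy)-2-[3,4-bis(benzyloxy)phenyl]-8-bromochroman-3-ol (1.5 equiv)
Product: 18 (2R,4S)-7-(benzyloxy)-2-[3,4-bis(benzyloxy)phenyl]-4-[(2R,3S)-5,7-bis(benzyloxy)-2-[3,4-bis(benzyloxy)phenyl]-8-bromo-3-hydroxychroman-6-yl]chroman-3-one, via benzylic carbinol 16 (not isolated), via benzylic cation 17 (not isolated)
Conditions: BF3·OEt2 (0.5 equiv), CH2Cl2, −78 to −30 °C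
Reagents that add atoms: none
Why: Proposed new method: BF3 should activate the aldehyde of 12 for Friedel–Crafts hydroxyalkylation by C6 of 15 (the only free position of the phloroglucinol-type ring, C8 being blocked by bromine), giving carbinol 16 as an epimer mixture that ionises at once to the 2,4,6-trioxygenated benzylic cation 17, so both epimers converge. The bond from C3 to the ring-fusion aryl carbon (C3a of the dihydrobenzofuran, C4a of the flavan) then shifts to the cationic carbon through a phenonium-type bridged transition state stabilised by the para benzyloxy group and the ortho ring oxygen, and loss of the silyl group from the resulting silyloxocarbenium ion gives the C3 ketone. The closest known reactions are the semipinacol ring expansion of β-silyloxy benzylic cations (1-(α-hydroxybenzyl)indan-1-ol to 1-aryl-2-tetralone type) and acid-mediated interflavan Friedel–Crafts couplings of 8-bromo-protected catechins; their union in one operation on a 3-silyloxy-2,3-dihydrobenzofuran-3-carbaldehyde is new. Ring C is closed by ring expansion rather than cyclisation: a 1,2-aryl shift (formally 3-exo ipso attack on the cation, then cleavage of the old C3–aryl bond) inserts the former aldehyde carbon between C3 and C4a as C4, five ring atoms becoming six. The new stereocentre C4 is set under substrate control: the cationic carbon sits on the ring face trans to the C2 aryl group (fixed by the 3R centre made in steps 6 and 7), and in the bridged transition state the bulky catechin aryl should take the outward, equatorial-like position, away from the axial C2–H, which gives the 2,4-cis (4S) ketone while C2 is untouched and C3 becomes trigonal. The step needs ionisation of the exocyclic C–O bond only and migration of the aryl carbon rather than C2: the tertiary oxygen is capped as a silyl ether so that only the newly formed, boron-bound secondary oxygen leaves, and C2 is inductively deactivated by O1 whereas the aryl carbon is activated by two oxygen donors.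

Step 13
Reactants: 18 (2R,4S)-7-(benzyloxy)-2-[3,4-bis(benzyloxy)phenyl]-4-[(2R,3S)-5,7-bis(benzyloxy)-2-[3,4-bis(benzyloxy)phenyl]-8-bromo-3-hydroxychroman-6-yl]chroman-3-one
Product: 19 (2R,3R,4S)-7-(benzyloxy)-2-[3,4-bis(benzyloxy)phenyl]-4-[(2R,3S)-5,7-bis(benzyloxy)-2-[3,4-bis(benzyloxy)phenyl]-8-bromo-3-hydroxychroman-6-yl]chroman-3-ol
Conditions: LiBH(s-Bu)3 (3 equiv), LiBr (3 equiv), THF, −78 °C; aq. NH4Cl
Reagents that add atoms: none
Why: The bulky trialkylborohydride should attack the C3 ketone from the face opposite the two cis aryl groups at C2 and C4 (equatorial attack), giving the axial 3R alcohol and hence the all-cis array, as in the known reduction of protected flavan-3-ones to 2,3-cis flavan-3-ols.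

Step 14
Reactants: 19 (2R,3R,4S)-7-(benzyloxy)-2-[3,4-bis(benzyloxy)phenyl]-4-[(2R,3S)-5,7-bis(benzyloxy)-2-[3,4-bis(benzyloxy)phenyl]-8-bromo-3-hydroxychroman-6-yl]chroman-3-ol
Product: 20 (2R,3R,4S)-2-(3,4-dihydroxyphenyl)-4-[(2R,3S)-2-(3,4-dihydroxyphenyl)-3,5,7-trihydroxychroman-6-yl]chroman-3,7-diol
Conditions: H2 (1 atm), Pd(OH)2/C, Et3N (1.5 equiv), THF/MeOH, rt
Reagents that add atoms: none
Why: Hydrogenolysis should cleave the seven benzyl ethers and the C8 aryl bromide in one operation, with triethylamine taking up the hydrogen bromide, and does not touch the five stereocentres.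

**Compound list**

1 | 2,4-dihydroxyphenylacetic acid | OC(=O)Cc1ccc(O)cc1O | starting material
2 | 6-hydroxy-1-benzofuran-2(3H)-one | O=C1Cc2ccc(O)cc2O1 | intermediate
3 | 3,4-bis(benzyloxy)benzaldehyde | O=Cc1ccc(OCc2ccccc2)c(OCc2ccccc2)c1 | starting material
4 | (E)-3-[3,4-bis(benzyloxy)benzylidene]-6-hydroxy-1-benzofuran-2(3H)-one | O=C1Oc2cc(O)ccc2/C1=C\c1ccc(OCc2ccccc2)c(OCc2ccccc2)c1 | intermediate
5 | (E)-6-(benzyloxy)-3-[3,4-bis(benzyloxy)benzylidene]-1-benzofuran-2(3H)-one | O=C1Oc2cc(OCc3ccccc3)ccc2/C1=C\c1ccc(OCc2ccccc2)c(OCc2ccccc2)c1 | intermediate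
6 | (E)-2-[4-(benzyloxy)-2-hydroxyphenyl]-3-[3,4-bis(benzyloxy)phenyl]prop-2-en-1-ol | OC/C(c1ccc(OCc2ccccc2)cc1O)=C/c1ccc(OCc2ccccc2)c(OCc2ccccc2)c1 | intermediate
7 | (E)-2-[2-(allyloxy)-4-(benzyloxy)phenyl]-3-[3,4-bis(benzyloxy)phenyl]prop-2-en-1-ol | OC/C(c1ccc(OCc2ccccc2)cc1OCC=C)=C/c1ccc(OCc2ccccc2)c(OCc2ccccc2)c1 | intermediate
8 | [(2S,3S)-2-[2-(allyloxy)-4-(benzyloxy)phenyl]-3-[3,4-bis(benzyloxy)phenyl]oxiran-2-yl]methanol | OC[C@]1(c2ccc(OCc3ccccc3)cc2OCC=C)O[C@H]1c1ccc(OCc2ccccc2)c(OCc2ccccc2)c1 | intermediate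
9 | [(2S,3S)-2-[4-(benzyloxy)-2-hydroxyphenyl]-3-[3,4-bis(benzyloxy)phenyl]oxiran-2-yl]methanol (epoxy phenol, formed as its phenoxide) | OC[C@]1(c2ccc(OCc3ccccc3)cc2O)O[C@H]1c1ccc(OCc2ccccc2)c(OCc2ccccc2)c1 | intermediate
10 | (2R,3S)-6-(benzyloxy)-2-[3,4-bis(benzyloxy)phenyl]-3-(hydroxymethyl)-2,3-dihydro-1-benzofuran-3-ol | c1ccccc1COc1ccc2c(c1)O[C@H](c1ccc(OCc3ccccc3)c(OCc3ccccc3)c1)[C@@]2(O)CO | intermediate
11 | (2R,3R)-6-(benzyloxy)-2-[3,4-bis(benzyloxy)phenyl]-3-hydroxy-2,3-dihydro-1-benzofuran-3-carbaldehyde | c1ccccc1COc1ccc2c(c1)O[C@H](c1ccc(OCc3ccccc3)c(OCc3ccccc3)c1)[C@@]2(O)C=O | intermediate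
12 | (2R,3R)-6-(benzyloxy)-2-[3,4-bis(benzyloxy)phenyl]-3-[(trimethylsilyl)oxy]-2,3-dihydro-1-benzofuran-3-carbaldehyde | c1ccccc1COc1ccc2c(c1)O[C@H](c1ccc(OCc3ccccc3)c(OCc3ccccc3)c1)[C@@]2(O[Si](C)(C)C)C=O | intermediate
13 | (+)-catechin, (2R,3S)-2-(3,4-dihydroxyphenyl)chroman-3,5,7-triol | O[C@H]1Cc2c(O)cc(O)cc2O[C@@H]1c1ccc(O)c(O)c1 | starting material
14 | (2R,3S)-5,7-bis(benzyloxy)-2-[3,4-bis(benzyloxy)phenyl]chroman-3-ol | O[C@H]1Cc2c(OCc3ccccc3)cc(OCc3ccccc3)cc2O[C@@H]1c1ccc(OCc2ccccc2)c(OCc2ccccc2)c1 | intermediate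
15 | (2R,3S)-5,7-bis(benzyloxy)-2-[3,4-bis(benzyloxy)phenyl]-8-bromochroman-3-ol | O[C@H]1Cc2c(OCc3ccccc3)cc(OCc3ccccc3)c(Br)c2O[C@@H]1c1ccc(OCc2ccccc2)c(OCc2ccccc2)c1 | intermediate
16 | (2R,3S)-6-(benzyloxy)-2-[3,4-bis(benzyloxy)phenyl]-3-{hydroxy[(2R,3S)-5,7-bis(benzyloxy)-2-[3,4-bis(benzyloxy)phenyl]-8-bromo-3-hydroxychroman-6-yl]methyl}-3-[(trimethylsilyl)oxy]-2,3-dihydro-1-benzofuran (benzylic carbinol, both epimers at the carbinol carbon) | c1ccccc1COc1ccc2c(c1)O[C@H](c1ccc(OCc3ccccc3)c(OCc3ccccc3)c1)[C@@]2(O[Si](C)(C)C)C(O)c1c(OCc3ccccc3)c(Br)c2c(c1OCc3ccccc3)C[C@H](O)[C@@H](c1ccc(OCc3ccccc3)c(OCc3ccccc3)c1)O2 | intermediate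
17 | benzylic carbenium ion formed from 16 by loss of hydroxide (charge on the exocyclic carbon between C3 of the dihydrobenzofuran and C6 of the catechin unit) | c1ccccc1COc1ccc2c(c1)O[C@H](c1ccc(OCc3ccccc3)c(OCc3ccccc3)c1)[C@@]2(O[Si](C)(C)C)[CH+]c1c(OCc3ccccc3)c(Br)c2c(c1OCc3ccccc3)C[C@H](O)[C@@H](c1ccc(OCc3ccccc3)c(OCc3ccccc3)c1)O2 | intermediate
18 | (2R,4S)-7-(benzyloxy)-2-[3,4-bis(benzyloxy)phenyl]-4-[(2R,3S)-5,7-bis(benzyloxy)-2-[3,4-bis(benzyloxy)phenyl]-8-bromo-3-hydroxychroman-6-yl]chroman-3-one | c1ccccc1COc1ccc2c(c1)O[C@H](c1ccc(OCc3ccccc3)c(OCc3ccccc3)c1)C(=O)[C@@H]2c1c(OCc3ccccc3)c(Br)c2c(c1OCc3ccccc3)C[C@H](O)[C@@H](c1ccc(OCc3ccccc3)c(OCc3ccccc3)c1)O2 | intermediate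
19 | (2R,3R,4S)-7-(benzyloxy)-2-[3,4-bis(benzyloxy)phenyl]-4-[(2R,3S)-5,7-bis(benzyloxy)-2-[3,4-bis(benzyloxy)phenyl]-8-bromo-3-hydroxychroman-6-yl]chroman-3-ol | c1ccccc1COc1ccc2c(c1)O[C@H](c1ccc(OCc3ccccc3)c(OCc3ccccc3)c1)[C@H](O)[C@@H]2c1c(OCc3ccccc3)c(Br)c2c(c1OCc3ccccc3)C[C@H](O)[C@@H](c1ccc(OCc3ccccc3)c(OCc3ccccc3)c1)O2 | intermediate
20 | (2R,3R,4S)-2-(3,4-dihydroxyphenyl)-4-[(2R,3S)-2-(3,4-dihydroxyphenyl)-3,5,7-trihydroxychroman-6-yl]chroman-3,7-diol | Oc1ccc2c(c1)O[C@H](c1ccc(O)c(O)c1)[C@H](O)[C@@H]2c1c(O)cc2c(c1O)C[C@H](O)[C@@H](c1ccc(O)c(O)c1)O2 | target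

**Summary**

Total step count: 14. Longest linear sequence: 12 steps (steps 1 to 9, then 12, 13 and 14).

Steps most likely to fail:

Step 12 (proposed new method). The hydroxyalkylation at the hindered C6 position of 15 may be too slow. The tertiary benzylic C3–O bond may ionise in competition, followed by loss of the C2 proton and aromatisation to a benzofuran. C2 may migrate instead of the aryl carbon.

Step 6. The epoxide carries a para-alkoxyphenyl group on its benzylic carbon and may be opened under the Lewis-acidic titanium conditions (by isopropanol, tartrate or hydroperoxide). Binding of the ortho-allyloxy oxygen to titanium may also erode the face selectivity. Fallback, setting out from 7: the alkene is epoxidised without a metal by the chiral-dioxirane (Shi) epoxidation, which is not directed by the hydroxyl group and runs near pH 10. The L-fructose-derived ketone (mirror image of the usual D-fructose catalyst, which gives the 3R benzylic configuration with (E)-cinnamyl-type alkenes) is used with KHSO5 (as 2KHSO5·KHSO4·K2SO4), K2CO3, MeCN/dimethoxymethane/H2O at 0 °C. It makes no new compound and comes back to the route at 8.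

Step 13. The basic, hindered borohydride may abstract the doubly benzylic C4 proton (or the C2 proton) instead of adding to the crowded carbonyl, returning partly epimerised ketone, or hydride delivery may lose its face selectivity. Fallback, setting out from 18: the carbonyl is reduced by catalytic asymmetric hydrogenation under dynamic kinetic resolution with a divalent ruthenium diphosphine–diamine complex (RuCl2[(S)-Xyl-BINAP][(S)-DAIPEN] or its mirror image, KOt-Bu, H2, i-PrOH). This method is known to turn α-aryl and α,α'-disubstituted cyclic ketones into all-cis alcohols. Here epimerisation at C2 and C4 is used instead of avoided; the catalyst antipode matched to the catechin unit would be chosen by comparing the two. No new compound is made and the route is rejoined at 19.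

**Further compounds**

F0 | step 6 | none | none
F0 | step 13 | none | none
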